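Ash and cedar carry the same charges for the same time and differ in which species trickles in: partner in ash, starting material in cedar.

| setting | amber | violet | green | birch | maple | ash | cedar |
|---|---|---|---|---|---|---|---|
| starting material | 0.11 M | 0.11 M | 0.11 M | 0.11 M | 0.11 M | 0.11 M | 0.11 M (fed, over 9.60 h) |
| partner | 0.11 M | 0.11 M | 0.11 M | 0.110 M | 0.110 M | 0.110 M (fed, over 9.60 h) | 0.110 M |
| reagent | 0.132 M | 0.066 M | 0.26 M | 0.132 M | 0.132 M | 0.132 M | 0.132 M |
| remark | run made earlier | run made earlier | run made earlier | a single well-mixed tank run continuously and read at steady state, 12 h in it on average | a closed flask charged with all of it at once and left for 12 h | all but partner at the start; partner goes in evenly over 9.60 h, the run ends at 12 h | all but starting material at the start; starting material goes in evenly over 9.60 h, the run ends at 12 h |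
| time |  |  |  |  | 12 h | 12 h | 12 h |

| run | time / h | open intermediate / % | target / % | starting material / % |
|---|---|---|---|---|
| amber | 0.500 | 7 | 1 | 90 |
| amber | 0.833 | 11 | 0 | 88 |
| amber | 1.33 | 15 | 1 | 87 |
| amber | 2.00 | 18 | 0 | 80 |
| amber | 3.00 | 19 | 3 | 74 |
| amber | 5.00 | 24 | 5 | 59 |
| amber | 8.00 | 25 | 8 | 52 |
| violet | 1.00 | 6 | 1 | 93 |
| violet | 2.00 | 10 | 0 | 87 |
| violet | 3.00 | 12 | 0 | 86 |
| violet | 4.00 | 16 | 0 | 82 |
| violet | 5.00 | 17 | 2 | 81 |
| violet | 6.00 | 17 | 0 | 77 |
| violet | 8.00 | 16 | 5 | 75 |
| green | 0.500 | 12 | 0 | 87 |
| green | 0.833 | 20 | 0 | 78 |
| green | 1.33 | 28 | 0 | 69 |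
| green | 2.00 | 31 | 2 | 60 |
| green | 3.00 | 35 | 5 | 54 |
| green | 5.00 | 34 | 13 | 38 |
| green | 8.00 | 27 | 17 | 24 |

(standard deviation of a reading: 1.5 percentage points)

- the stated concentrations are those of everything mixed, before any reaction; amounts are the same in each set-up
- the feed brings no volume worth counting
- the earlier runs were made in a closed, stirred flask

1. the set-up with the highest amount of open intermediate at the outlet or at the end, in percent of the starting material put in ("none" if the first two lie within 2 percentage points) (birch / maple / ash / cedar / none)
2. amount of open intermediate at the outlet or at the end, in percent of the starting material put in, birch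
3. amount of open intermediate at the outlet or at the end, in percent of the starting material put in, maple
4. amount of open intermediate at the outlet or at the end, in percent of the starting material put in, ash
5. amount of open intermediate at the outlet or at the end, in percent of the starting material put in, cedar

Starting material and partner were charged equal in the earlier runs, so those charges cannot separate them. The reckoning here assumes that starting material falls in proportion to itself and to reagent, with a constant k, which is pseudo-first-order while reagent stays near its charge. Integrating gives the fraction left as f = exp(−s·t/τ). Here s is the share of the reagent charge still present, averaged over the time t, and τ is the fresh-reagent time constant, the reciprocal of k times the reagent charge.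

The green run reads 69 % left at 1.33 h, so, taking s as whole there, k reads 1.07 M⁻¹ h⁻¹, and birch, maple, ash and cedar, charged with 0.132 M of reagent, read τ = 7.06 h. At 8.00 h the green run reads s = 0.639, so its mean reagent reads 0.0938 M below the charge. That reading is more than the 0.0836 M of starting material the green run reads as lost by then, so reagent appears to have a second consumer, probably partner.

The feed time 9.60 h is longer than τ, so the order of charging should count. In ash, starting material meets fresh reagent while partner arrives slowly, whereas in cedar, partner meets it first. This reckoning expects ash above cedar.

The forecast differs, holding that “ash and cedar match”. It gives birch 17 %, maple 21 %, ash 24 %, cedar 24 %, best none.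

The flask gives birch 17.4 %, maple 19.6 %, ash 28.3 %, cedar 16.0 %, best ash.

    starting material + reagent → open intermediate (k = 1.10 M⁻¹ h⁻¹)
    reagent + partner → second intermediate (k = 1.40 M⁻¹ h⁻¹)
    open intermediate + second intermediate → target (k = 1.80 M⁻¹ h⁻¹)
    2 open intermediate → homo product (k = 0.830 M⁻¹ h⁻¹)
    target ⇌ isomer of the product (K = 0.660, k = 0.0640 h⁻¹)
    reagent + target → over-reaction product (k = 0.380 M⁻¹ h⁻¹)
    starting material + second intermediate → side product (k = 0.240 M⁻¹ h⁻¹)

With reagent + partner to second intermediate struck out, cedar gives 39.6 % instead of 16.0 %. Ash ends with 39.3 % of its starting material left, which through τ means s = 0.550.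

The neighbour of ash charged with 0.044 M of starting material has the same τ, since τ holds no starting-material charge. The ash share then gives 39.3 % left, and a whole share gives 18.3 %. The computed flask leaves 29.6 %, with 35.9 % of its reagent remaining against 19 % in ash.

(The data were computed on assumed constants.)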